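**Plan**
- Retrosynthetic cuts: (a) the O–Si bond at the side-chain carbinol; (b) in the oxepane, the ring O1–C7H2 bond together with the exocyclic allylic CH2–OAc bond; (c) the C–C bond between the first and second CH2 of the side chain on the quaternary ring carbon C2.
- Enabling feature: ring atoms O1–C7–C6 and the exocyclic CH–CH2OAc form a 1,4-dioxygenated 2-alkylbut-2-ene. This is the 1,4-adduct of the C2 tertiary alkoxide and acetate across a 2-substituted buta-1,3-diene tied to the carbinol through ring carbons C3–C5, and that diene is the intact terminus of myrcene.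
- Forward order: epoxide 5 from myrcene (steps 1–4); bromide 11 from 4-methylpent-3-en-1-ol (steps 5–9); CuI-catalysed Grignard opening of the epoxide joins the chain (step 10); the only ring, the oxepane, is closed by oxidative 1,4-oxyacetoxylation (step 13); desilylation ends the route.
- Stereochemistry: ring C3 (R) and C2 (S) come from the tartrate-controlled kinetic resolution/epoxidation of a racemic isopropenyl carbinol (step 3). Side-chain C4 (R) and C5 (R) come from a (Z)-crotylboration (step 6). The E alkene comes from the geometry of the allylpalladium intermediate in step 13.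

Key step: step 13

Remark: for the acyclic intermediates the locants C1–C16 follow the hexadecane names (C1 = vinyl CH2), and C3a denotes the methylidene carbon on C3; the oxepanes carry ring locants.

**Step 1**
Reactants: 1 myrcene (7-methyl-3-methylideneocta-1,6-diene)
Product: 2 rac-2,2-dimethyl-3-(3-methylidenepent-4-en-1-yl)oxirane
Conditions: mCPBA (1.0 equiv), NaHCO3, CH2Cl2, 0 °C
Reagents that add atoms: meta-chloroperoxybenzoic acid, OOC(=O)c1cccc(Cl)c1
Why: Prilezhaev epoxidation, in which the electrophilic peracid should select the electron-rich trisubstituted alkene over the mono- and 1,1-disubstituted termini of the conjugated diene; the racemate suffices because step 3 sets the configuration.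

**Step 2**
Reactants: 2 rac-2,2-dimethyl-3-(3-methylidenepent-4-en-1-yl)oxirane
Product: 3 rac-2-methyl-6-methylideneocta-1,7-dien-3-ol
Conditions: Et2AlCl, LiTMP (forms Et2Al(TMP)), toluene, 0 °C; H2O work-up
Reagents that add atoms: none
Why: Aluminium amide-mediated isomerization of an epoxide to an allylic alcohol, in which aluminium binds the oxirane oxygen and the hindered amide removes a proton from a geminal methyl group in a syn elimination across the tertiary C–O bond, which should give the isopropenyl carbinol regioselectively and leave the diene alone.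

**Step 3**
Reactants: 3 rac-2-methyl-6-methylideneocta-1,7-dien-3-ol
Product: 4 (1R)-4-methylidene-1-[(2S)-2-methyloxiran-2-yl]hex-5-en-1-ol
Conditions: Ti(OiPr)4 (10 mol%), D-(–)-diisopropyl tartrate (15 mol%), t-BuOOH (0.45 equiv), 4 Å MS, CH2Cl2, –20 °C
Reagents that add atoms: tert-butyl hydroperoxide, CC(C)(C)OO
Why: Sharpless kinetic resolution by asymmetric epoxidation, in which the D-tartrate catalyst should epoxidize the (R)-carbinol far faster than its enantiomer and, as is general for secondary allylic alcohols, on the face that gives the erythro product, so that the carbinol carbon (R) is set by enantiomer selection and the oxirane carbon (S) by hydroxyl-directed oxygen delivery; the remote diene is not reached by the directing hydroxyl and the yield is limited to half of 3.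

**Step 4**
Reactants: 4 (1R)-4-methylidene-1-[(2S)-2-methyloxiran-2-yl]hex-5-en-1-ol
Product: 5 triethyl{[(1R)-4-methylidene-1-[(2S)-2-methyloxiran-2-yl]hex-5-en-1-yl]oxy}silane
Conditions: TESCl, imidazole, DMF, 0 °C → rt
Reagents that add atoms: chlorotriethylsilane, CC[Si](Cl)(CC)CC
Why: Standard silylation of the secondary alcohol, which keeps the hydroxyl from quenching the Grignard reagent in step 10 and can later be removed in the presence of the more robust silyl ether of the other fragment.

**Step 5**
Reactants: 6 4-methylpent-3-en-1-ol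
Product: 7 4-methylpent-3-enal
Conditions: Dess–Martin periodinane, NaHCO3, CH2Cl2, 0 °C; used at once as a cold, filtered solution
Reagents that add atoms: none
Why: Dess–Martin oxidation under buffered, non-enolizing conditions should give the β,γ-unsaturated aldehyde without migration of the double bond into conjugation.

**Step 6**
Reactants: 7 4-methylpent-3-enal
Product: 8 (3R,4R)-3,7-dimethylocta-1,6-dien-4-ol
Conditions: cis-but-2-ene, KOt-Bu, n-BuLi, THF, –78 → –45 °C; (–)-Ipc2BOMe [from (+)-α-pinene], –78 °C; BF3·OEt2; then 7, –78 °C; NaOH, H2O2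
Reagents that add atoms: (Z)-crotyldiisopinocampheylborane, C/C=C\CB([C@@H]1C[C@@H]2C[C@H]([C@H]1C)C2(C)C)[C@@H]1C[C@@H]2C[C@H]([C@H]1C)C2(C)C, made in the flask from cis-but-2-ene, C/C=C\C
Why: Brown crotylboration through a closed chair transition state, in which the Z-crotyl geometry gives the syn methyl/hydroxyl pair and the isopinocampheyl groups derived from (+)-α-pinene direct the attack to the Si face of the aldehyde, setting (3R,4R).

**Step 7**
Reactants: 8 (3R,4R)-3,7-dimethylocta-1,6-dien-4-ol
Product: 9 tert-butyl{[(3R,4R)-3,7-dimethylocta-1,6-dien-4-yl]oxy}dimethylsilane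
Conditions: TBSOTf, 2,6-lutidine, CH2Cl2, –78 → 0 °C
Reagents that add atoms: tert-butyldimethylsilyl trifluoromethanesulfonate, CC(C)(C)[Si](C)(C)OS(=O)(=O)C(F)(F)F
Why: Silylation of the hindered secondary alcohol with the silyl triflate gives an ether that survives the organometallic, acidic and oxidative steps up to the end.

**Step 8**
Reactants: 9 tert-butyl{[(3R,4R)-3,7-dimethylocta-1,6-dien-4-yl]oxy}dimethylsilane
Product: 10 (3R,4R)-4-[(tert-butyldimethylsilyl)oxy]-3,7-dimethyloct-6-en-1-ol
Conditions: 9-BBN, THF, 0 °C → rt; then NaOH, H2O2, 0 °C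
Reagents that add atoms: hydrogen peroxide, OO
Why: Hydroboration–oxidation with the bulky 9-BBN should add anti-Markovnikov to the monosubstituted alkene only, the trisubstituted alkene reacting much more slowly, and no stereocentre is touched.

**Step 9**
Reactants: 10 (3R,4R)-4-[(tert-butyldimethylsilyl)oxy]-3,7-dimethyloct-6-en-1-ol
Product: 11 {[(3R,4R)-1-bromo-3,7-dimethyloct-6-en-4-yl]oxy}(tert-butyl)dimethylsilane
Conditions: CBr4, PPh3, CH2Cl2, 0 °C
Reagents that add atoms: tetrabromomethane, BrC(Br)(Br)Br
Why: Appel bromination converts the primary alcohol into the bromide under neutral conditions that spare the silyl ether and the alkene.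

**Step 10**
Reactants: 11 {[(3R,4R)-1-bromo-3,7-dimethyloct-6-en-4-yl]oxy}(tert-butyl)dimethylsilane; 5 triethyl{[(1R)-4-methylidene-1-[(2S)-2-methyloxiran-2-yl]hex-5-en-1-yl]oxy}silane
Product: 13 (6R,7S,11R,12R)-12-[(tert-butyldimethylsilyl)oxy]-7,11,15-trimethyl-3-methylidene-6-[(triethylsilyl)oxy]hexadeca-1,14-dien-7-ol, via Grignard reagent 12 (not isolated)
Conditions: Mg, THF, rt → 40 °C; then CuI (10 mol%), 5, THF, –30 → 0 °C; aq. NH4Cl
Reagents that add atoms: none
Why: Copper-catalysed Grignard opening of an epoxide (SN2), in which the alkylcopper species attacks the unsubstituted oxirane CH2 of 5, forming the C8–C9 bond, freeing the tertiary alcohol and leaving the configuration of the quaternary carbon untouched, while the silyl ethers and the unactivated diene do not react.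

**Step 11**
Reactants: 13 (6R,7S,11R,12R)-12-[(tert-butyldimethylsilyl)oxy]-7,11,15-trimethyl-3-methylidene-6-[(triethylsilyl)oxy]hexadeca-1,14-dien-7-ol
Product: 14 (6R,7S,11R,12R)-12-[(tert-butyldimethylsilyl)oxy]-7,11,15-trimethyl-3-methylidenehexadeca-1,14-diene-6,7-diol
Conditions: PPTS (0.2 equiv), MeOH/CH2Cl2, 0 °C → rt
Reagents that add atoms: none
Why: Mild acid-catalysed methanolysis should cleave the triethylsilyl ether selectively, the hindered secondary tert-butyldimethylsilyl ether being much slower to solvolyse.

**Step 12**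
Reactants: 14 (6R,7S,11R,12R)-12-[(tert-butyldimethylsilyl)oxy]-7,11,15-trimethyl-3-methylidenehexadeca-1,14-diene-6,7-diol
Product: 15 (6R,7S,11R,12R)-12-[(tert-butyldimethylsilyl)oxy]-7-hydroxy-7,11,15-trimethyl-3-methylidenehexadeca-1,14-dien-6-yl acetate
Conditions: Ac2O (1.5 equiv), pyridine, DMAP (5 mol%), CH2Cl2, 0 °C
Reagents that add atoms: acetic anhydride, CC(=O)OC(C)=O
Why: Acylation under these mild conditions should take the secondary hydroxyl only, the tertiary hydroxyl being too hindered, which installs the ring acetate and leaves the tertiary alcohol as the sole free nucleophile for step 13.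

**Step 13**
Reactants: 15 (6R,7S,11R,12R)-12-[(tert-butyldimethylsilyl)oxy]-7-hydroxy-7,11,15-trimethyl-3-methylidenehexadeca-1,14-dien-6-yl acetate
Product: 16 (2S,3R,6E)-6-(2-acetoxyethylidene)-2-{(4R,5R)-5-[(tert-butyldimethylsilyl)oxy]-4,8-dimethylnon-7-en-1-yl}-2-methyloxepan-3-yl acetate
Conditions: Pd(OAc)2 (5 mol%), p-benzoquinone (20 mol%), MnO2 (1.5 equiv), acetone/AcOH (4:1), rt
Reagents that add atoms: acetic acid, CC(O)=O
Why: Proposed new method: Pd(OAc)2 (divalent palladium) binds the 2-substituted butadiene of 15, the tethered tertiary C7 hydroxyl adds anti to the metal at the methylidene carbon C3a to give an η3-allylpalladium over C3–C2–C1, benzoquinone-activated attack of acetate at the unsubstituted terminus C1 completes the 1,4-addition, and the zerovalent palladium released is reoxidised by benzoquinone/MnO2. The closest known reaction type is the Pd(OAc)2/benzoquinone intramolecular 1,4-oxyacetoxylation of conjugated dienols, established for hydroxyl tethers on a diene terminus that close five- and six-membered rings, whereas here the tether sits on the internal diene carbon and a tertiary alcohol closes a seven-membered ring. The oxepane closes in the 7-endo-trig mode at the coordinated C3=C3a bond. No stereocentre is formed; the alkene geometry is set by attack on the preferred s-trans diene, which puts C3a trans and C4 cis to C1 in the allyl (the fully substituted allyl terminus does not readily invert), so that acetate attack at C1 gives the E alkene. The step needs addition at C3a in preference to C3 (6-exo) and to intermolecular acetate, which rests on three points: only terminal attack leads to the stabilised allyl complex whereas the alkylpalladium from attack at C3 has no β-hydrogen and can only revert, the C6 and C12 oxygens are masked as acetate and silyl ether, and the medium is poor in free acetate. If acetate adds first at C1, the hydroxyl can still close on the resulting allyl at C3a and the same product results.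

**Step 14**
Reactants: 16 (2S,3R,6E)-6-(2-acetoxyethylidene)-2-{(4R,5R)-5-[(tert-butyldimethylsilyl)oxy]-4,8-dimethylnon-7-en-1-yl}-2-methyloxepan-3-yl acetate
Product: 17 (2S,3R,6E)-6-(2-acetoxyethylidene)-2-[(4R,5R)-5-hydroxy-4,8-dimethylnon-7-en-1-yl]-2-methyloxepan-3-yl acetate (target)
Conditions: HF·pyridine, pyridine, THF, 0 °C → rt
Reagents that add atoms: none
Why: Buffered fluoride cleavage of the Si–O bond should free the side-chain alcohol without acyl migration or loss of the two acetates, which a basic fluoride source could cause.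

**Compound list**
1 | myrcene (7-methyl-3-methylideneocta-1,6-diene) | C=CC(=C)CCC=C(C)C | starting material
2 | rac-2,2-dimethyl-3-(3-methylidenepent-4-en-1-yl)oxirane | C=CC(=C)CCC1OC1(C)C | intermediate
3 | rac-2-methyl-6-methylideneocta-1,7-dien-3-ol | C=CC(=C)CCC(O)C(C)=C | intermediate
4 | (1R)-4-methylidene-1-[(2S)-2-methyloxiran-2-yl]hex-5-en-1-ol | C=CC(=C)CC[C@@H](O)[C@]1(C)CO1 | intermediate
5 | triethyl{[(1R)-4-methylidene-1-[(2S)-2-methyloxiran-2-yl]hex-5-en-1-yl]oxy}silane | C=CC(=C)CC[C@@H](O[Si](CC)(CC)CC)[C@]1(C)CO1 | intermediate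
6 | 4-methylpent-3-en-1-ol | CC(C)=CCCO | starting material
7 | 4-methylpent-3-enal | CC(C)=CCC=O | intermediate
8 | (3R,4R)-3,7-dimethylocta-1,6-dien-4-ol | C=C[C@@H](C)[C@H](O)CC=C(C)C | intermediate
9 | tert-butyl{[(3R,4R)-3,7-dimethylocta-1,6-dien-4-yl]oxy}dimethylsilane | C=C[C@@H](C)[C@H](O[Si](C)(C)C(C)(C)C)CC=C(C)C | intermediate
10 | (3R,4R)-4-[(tert-butyldimethylsilyl)oxy]-3,7-dimethyloct-6-en-1-ol | OCC[C@@H](C)[C@H](O[Si](C)(C)C(C)(C)C)CC=C(C)C | intermediate
11 | {[(3R,4R)-1-bromo-3,7-dimethyloct-6-en-4-yl]oxy}(tert-butyl)dimethylsilane | BrCC[C@@H](C)[C@H](O[Si](C)(C)C(C)(C)C)CC=C(C)C | intermediate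
12 | {(3R,4R)-4-[(tert-butyldimethylsilyl)oxy]-3,7-dimethyloct-6-en-1-yl}magnesium bromide | Br[Mg]CC[C@@H](C)[C@H](O[Si](C)(C)C(C)(C)C)CC=C(C)C | intermediate
13 | (6R,7S,11R,12R)-12-[(tert-butyldimethylsilyl)oxy]-7,11,15-trimethyl-3-methylidene-6-[(triethylsilyl)oxy]hexadeca-1,14-dien-7-ol | C=CC(=C)CC[C@@H](O[Si](CC)(CC)CC)[C@@](C)(O)CCC[C@@H](C)[C@H](O[Si](C)(C)C(C)(C)C)CC=C(C)C | intermediate
14 | (6R,7S,11R,12R)-12-[(tert-butyldimethylsilyl)oxy]-7,11,15-trimethyl-3-methylidenehexadeca-1,14-diene-6,7-diol | C=CC(=C)CC[C@@H](O)[C@@](C)(O)CCC[C@@H](C)[C@H](O[Si](C)(C)C(C)(C)C)CC=C(C)C | intermediate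
15 | (6R,7S,11R,12R)-12-[(tert-butyldimethylsilyl)oxy]-7-hydroxy-7,11,15-trimethyl-3-methylidenehexadeca-1,14-dien-6-yl acetate | C=CC(=C)CC[C@@H](OC(C)=O)[C@@](C)(O)CCC[C@@H](C)[C@H](O[Si](C)(C)C(C)(C)C)CC=C(C)C | intermediate
16 | (2S,3R,6E)-6-(2-acetoxyethylidene)-2-{(4R,5R)-5-[(tert-butyldimethylsilyl)oxy]-4,8-dimethylnon-7-en-1-yl}-2-methyloxepan-3-yl acetate | CC(=O)OC/C=C1\CC[C@@H](OC(C)=O)[C@](C)(CCC[C@@H](C)[C@H](O[Si](C)(C)C(C)(C)C)CC=C(C)C)OC1 | intermediate
17 | (2S,3R,6E)-6-(2-acetoxyethylidene)-2-[(4R,5R)-5-hydroxy-4,8-dimethylnon-7-en-1-yl]-2-methyloxepan-3-yl acetate | CC(=O)OC/C=C1\CC[C@@H](OC(C)=O)[C@](C)(CCC[C@@H](C)[C@H](O)CC=C(C)C)OC1 | target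

**Count**
Total steps: 14. Longest linear sequence: 10 steps (6 → 17, steps 5–14); the myrcene branch adds steps 1–4.

**Steps most likely to fail, with fallbacks**

Step 13 (Proposed new method). The hindered tertiary hydroxyl may add too slowly in the endo mode, so that acetate from the medium adds to the diene first and the open-chain diacetate accumulates, or the allyl terminus may form with the other geometry and lead to the Z alkene. The fallback sets out from 15 and comes back at 16 with known reactions. Compound 15 is treated with Pd(OAc)2 (5 mol%), LiOAc, catalytic p-benzoquinone and MnO2 in AcOH at rt, the established intermolecular 1,4-diacetoxylation of 2-substituted buta-1,3-dienes, to give (2E,6R,7S,11R,12R)-3-(acetoxymethyl)-12-[(tert-butyldimethylsilyl)oxy]-7-hydroxy-7,11,15-trimethylhexadeca-2,14-diene-1,6-diyl diacetate F1 (either alkene isomer serves). F1 is then cyclised with Pd(PPh3)4 (zerovalent palladium, 5 mol%) and Et3N in THF at 50 °C in a Tsuji–Trost allylic etherification. Ionisation of the acetoxymethyl group on C3 gives the allyl over C3a–C3–C2, the syn/anti equilibrium at its secondary terminus C2 should funnel both isomers of F1 to the syn allyl, and the tertiary alkoxide attacks the primary terminus C3a to give 16 with the E alkene. Ionisation at C1 is expected to be unproductive and reversible, because ring closure from that allyl would need an eight-membered ring or a di-tertiary ether.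

Step 10. Attack at the neopentyl-type oxirane CH2 may be slow, so that magnesium halide-induced rearrangement of the 2,2-disubstituted epoxide to an aldehyde, or halohydrin formation, takes over. The fallback sets out from 11 and 5 and comes back at 13. Bromide 11 is converted with PhSO2Na in DMF at 60 °C into tert-butyl{[(3R,4R)-3,7-dimethyl-1-(phenylsulfonyl)oct-6-en-4-yl]oxy}dimethylsilane F2. F2 is lithiated (n-BuLi, THF, –78 °C) and the halide-free sulfonyl carbanion opens epoxide 5 (THF/HMPA, –78 → 0 °C) to give (6R,7S,11R,12R)-12-[(tert-butyldimethylsilyl)oxy]-7,11,15-trimethyl-3-methylidene-9-(phenylsulfonyl)-6-[(triethylsilyl)oxy]hexadeca-1,14-dien-7-ol F3 as a mixture of epimers at C9. Reductive desulfonylation (Na(Hg), Na2HPO4, MeOH, –20 °C) returns to 13.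

Step 6. The β,γ-double bond of aldehyde 7 may migrate into conjugation, or the volatile aldehyde may be lost before C–C bond formation, which would erode yield and selectivity. The fallback sets out from 6 and comes back at 8. Alcohol 6 is crotylated at the alcohol oxidation level by iridium-catalysed transfer hydrogenation, so that the aldehyde never accumulates: [Ir(cod)Cl]2, the SEGPHOS enantiomer that delivers the (4S) carbinol, 4-cyano-3-nitrobenzoic acid, Cs2CO3, but-3-en-2-yl acetate, THF, 90 °C. This reaction type is anti-selective and should give (3R,4S)-3,7-dimethylocta-1,6-dien-4-ol F4. Mitsunobu inversion of the carbinol (4-nitrobenzoic acid, PPh3, DIAD, toluene, 0 °C → rt) gives (3R,4R)-3,7-dimethylocta-1,6-dien-4-yl 4-nitrobenzoate F5, and K2CO3/MeOH returns to 8.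

**Further compounds**
F1 | step 13 | (2E,6R,7S,11R,12R)-3-(acetoxymethyl)-12-[(tert-butyldimethylsilyl)oxy]-7-hydroxy-7,11,15-trimethylhexadeca-2,14-diene-1,6-diyl diacetate | CC(=O)OC/C=C(COC(C)=O)\CC[C@@H](OC(C)=O)[C@@](C)(O)CCC[C@@H](C)[C@H](O[Si](C)(C)C(C)(C)C)CC=C(C)C
F2 | step 10 | tert-butyl{[(3R,4R)-3,7-dimethyl-1-(phenylsulfonyl)oct-6-en-4-yl]oxy}dimethylsilane | O=S(=O)(CC[C@@H](C)[C@H](O[Si](C)(C)C(C)(C)C)CC=C(C)C)c1ccccc1
F3 | step 10 | (6R,7S,11R,12R)-12-[(tert-butyldimethylsilyl)oxy]-7,11,15-trimethyl-3-methylidene-9-(phenylsulfonyl)-6-[(triethylsilyl)oxy]hexadeca-1,14-dien-7-ol (epimers at C9) | C=CC(=C)CC[C@@H](O[Si](CC)(CC)CC)[C@@](C)(O)CC(C[C@@H](C)[C@H](O[Si](C)(C)C(C)(C)C)CC=C(C)C)S(=O)(=O)c1ccccc1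
F4 | step 6 | (3R,4S)-3,7-dimethylocta-1,6-dien-4-ol | C=C[C@@H](C)[C@@H](O)CC=C(C)C
F5 | step 6 | (3R,4R)-3,7-dimethylocta-1,6-dien-4-yl 4-nitrobenzoate | C=C[C@@H](C)[C@H](OC(=O)c1ccc(cc1)[N+](=O)[O-])CC=C(C)C
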